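The route rests on disconnecting the bond between ring carbon C6 of the 4-pyranone and the first methylene of the undecyl chain. The pyranone ring (O1, C2–C6) carries methyls at C3/C5 and oxygen at C2/C6, so it has latent mirror symmetry: the target is the mono-alkylated derivative of 2,6-dimethoxy-3,5-dimethyl-4H-pyran-4-one, in which C2 and C6 are equivalent vinylogous-carbonate carbons. In one operation an 11-carbon Grignard reagent carrying its hydroxyl as a magnesium alkoxide adds to C6 and expels methoxide, which joins both halves, desymmetrises the ring and leaves the C2 methoxy group in place. The symmetric pyranone comes in three steps from dimethyl 3-oxopentanedioate; acetylation finishes the synthesis.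

Key step: step 4

Remark: the target has no stereocentre. Compound 2 is used as its mixture of diastereomers and enol forms, which converge in step 2; adduct 9 is transient and racemic.

Step 1
Reactants: 1 dimethyl 3-oxopentanedioate
Product: 2 dimethyl 2,4-dimethyl-3-oxopentanedioate
Conditions: MeI (2.1 equiv), K2CO3 (2.2 equiv), acetone, rt → reflux
Reagents that add atoms: iodomethane, CI
Why: Double C-alkylation of the two β-keto ester methylenes; after the first methylation the remaining CH2 is more acidic and less hindered than the CH(Me), so the second methyl should enter at the other α-carbon.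

Step 2
Reactants: 2 dimethyl 2,4-dimethyl-3-oxopentanedioate
Product: 3 4-hydroxy-6-methoxy-3,5-dimethyl-2H-pyran-2-one
Conditions: conc. H2SO4 containing a little oleum (dehydrating medium), 0 °C → rt; poured onto ice, extracted at once
Reagents that add atoms: none
Why: Acid-mediated lactonisation, in which the carbonyl oxygen of one ester attacks the protonated second ester, methanol is lost and enolisation gives the 4-hydroxy-2-pyranone (held as a hydroxypyrylium ion in the acid).

Step 3
Reactants: 3 4-hydroxy-6-methoxy-3,5-dimethyl-2H-pyran-2-one
Product: 5 2,6-dimethoxy-3,5-dimethyl-4H-pyran-4-one, via hydroxypyrylium triflate 4 (not isolated)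
Conditions: MeOTf (1.1 equiv), CH2Cl2, 0 °C → rt; then sat. aq. NaHCO3
Reagents that add atoms: methyl trifluoromethanesulfonate, COS(=O)(=O)C(F)(F)F
Why: O-methylation of a neutral protomeric ambident nucleophile with a hard methylating agent, which should occur at the oxygen that carries no proton (the lactone C=O); the hydroxypyrylium salt 4 is non-nucleophilic, so a second methylation is held back, and basic work-up removes the proton to give the symmetric 4-pyranone.

Step 4
Reactants: 5 2,6-dimethoxy-3,5-dimethyl-4H-pyran-4-one; 6 11-bromoundecan-1-ol
Product: 10 6-(11-hydroxyundecyl)-2-methoxy-3,5-dimethyl-4H-pyran-4-one, via chloromagnesium 11-bromoundecan-1-olate 7 (not isolated), via alkoxide Grignard reagent 8 (not isolated), via magnesium dienolate adduct 9 (not isolated)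
Conditions: 6 (1.4 equiv), i-PrMgCl (0.98 equiv per 6), THF, −20 °C; Mg turnings (I2 cat.), THF, 50 °C; then 5 (1.0 equiv), THF, −40 → 0 °C; sat. aq. NH4Cl
Reagents that add atoms: none
Why: The carbon–magnesium end of 8 adds in a conjugate (1,4) sense to C6 of the vinylogous carbonate O1–C6(OMe)=C5–C4=O of 5 and gives the magnesium dienolate 9 with a tetrahedral C6, which on warming and work-up expels methoxide and restores the aromatic 4-pyranone (addition–elimination at a vinylic carbon). The closest known reaction type is the conjugate addition–elimination of Grignard and organolithium reagents to β-alkoxy enones and to 2,6-dialkoxy-4-pyranones, used to desymmetrise such pyranones. No ring is closed and no stereocentre remains in the product. The step needs mono-substitution, 1,4- rather than 1,2-addition and attack by carbon rather than oxygen: C2 and C6 of 5 are equivalent so either gives the same product, adduct 9 is an enolate and resists a second addition, the C4 carbonyl is flanked by the C3 and C5 methyls and deactivated by two donor oxygens, and the chloromagnesium alkoxide end is a poor nucleophile at low temperature. The hydroxyl is carried as its magnesium alkoxide (deprotonation with slightly less than one equivalent of i-PrMgCl, so that no isopropyl Grignard is left to add to 5, then magnesium insertion), a known way to form Grignard reagents from halo alcohols without a protecting group.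

Step 5
Reactants: 10 6-(11-hydroxyundecyl)-2-methoxy-3,5-dimethyl-4H-pyran-4-one
Product: 11 11-(6-methoxy-3,5-dimethyl-4-oxo-4H-pyran-2-yl)undecyl acetate
Conditions: Ac2O, pyridine, DMAP (cat.), CH2Cl2, 0 °C → rt
Reagents that add atoms: acetic anhydride, CC(=O)OC(C)=O
Why: DMAP-catalysed acetylation of the primary alcohol; the methoxypyranone has no competing nucleophilic site and should survive these mild conditions.

Compound list
1 | dimethyl 3-oxopentanedioate | COC(=O)CC(=O)CC(=O)OC | starting material
2 | dimethyl 2,4-dimethyl-3-oxopentanedioate (mixture of diastereomers) | COC(=O)C(C)C(=O)C(C)C(=O)OC | intermediate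
3 | 4-hydroxy-6-methoxy-3,5-dimethyl-2H-pyran-2-one | COC1=C(C)C(O)=C(C)C(=O)O1 | intermediate
4 | 4-hydroxy-2,6-dimethoxy-3,5-dimethylpyrylium trifluoromethanesulfonate (not isolated) | COc1[o+]c(OC)c(C)c(O)c1C.[O-]S(=O)(=O)C(F)(F)F | intermediate
5 | 2,6-dimethoxy-3,5-dimethyl-4H-pyran-4-one | COc1oc(OC)c(C)c(=O)c1C | intermediate
6 | 11-bromoundecan-1-ol | OCCCCCCCCCCCBr | starting material
7 | chloromagnesium 11-bromoundecan-1-olate (not isolated) | Cl[Mg]OCCCCCCCCCCCBr | intermediate
8 | [11-(chloromagnesiooxy)undecyl]magnesium bromide (not isolated) | Cl[Mg]OCCCCCCCCCCC[Mg]Br | intermediate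
9 | bromomagnesium 2-[11-(chloromagnesiooxy)undecyl]-2,6-dimethoxy-3,5-dimethyl-2H-pyran-4-olate (racemic, not isolated) | COC1=C(C)C(O[Mg]Br)=C(C)C(OC)(CCCCCCCCCCCO[Mg]Cl)O1 | intermediate
10 | 6-(11-hydroxyundecyl)-2-methoxy-3,5-dimethyl-4H-pyran-4-one | COc1oc(CCCCCCCCCCCO)c(C)c(=O)c1C | intermediate
11 | 11-(6-methoxy-3,5-dimethyl-4-oxo-4H-pyran-2-yl)undecyl acetate | COc1oc(CCCCCCCCCCCOC(C)=O)c(C)c(=O)c1C | target

Total step count: 5
Longest linear sequence: 5 steps (1 → 2 → 3 → 5 → 10 → 11); compound 6 is commercial and enters at step 4.

Steps most likely to fail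

Step 4 (key step). The alkoxide-bearing Grignard reagent may form as a poorly soluble aggregate, Wurtz coupling may compete during magnesium insertion, and the alkoxide oxygen may compete with carbon for C6. A second substitution or 1,2-addition at C4 is a lesser concern. The fallback masks the hydroxyl so that a soluble mono-Grignard reagent can be used; it sets out from 6 and comes back to the route at 10. Silylation of 6 (TBSCl, imidazole, DMF, rt) should give (11-bromoundecyloxy)(tert-butyl)dimethylsilane F1. Magnesium insertion (Mg, THF, 40 °C) should give [11-(tert-butyldimethylsilyloxy)undecyl]magnesium bromide F2. Addition of F2 to 5 (THF, −40 → 0 °C) with loss of methoxide should give 6-[11-(tert-butyldimethylsilyloxy)undecyl]-2-methoxy-3,5-dimethyl-4H-pyran-4-one F3. Desilylation (TBAF, THF, 0 °C) should then give 10.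

Step 2. In the strong acid, ester hydrolysis followed by decarboxylation of the β-keto acid may compete with lactonisation, and the acyl ketene acetal of the product may be hydrolysed during the aqueous quench. The fallback closes the ring under neutral, non-aqueous conditions; it sets out from 2 and comes back at 3. Mono-saponification of the symmetric diester (KOH, 1.0 equiv, THF–H2O, 0 °C, cold acidification) should give 5-methoxy-2,4-dimethyl-3,5-dioxopentanoic acid F4, kept cold and used at once. Activation of the acid with DCC (CH2Cl2, 0 °C) should let the ester carbonyl oxygen close the six-membered ring and, after enolisation, give 3.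

Step 3. Methylation may occur at the hydroxyl oxygen instead of the lactone carbonyl oxygen, or a second methylation may follow if the pyrylium intermediate is deprotonated in the flask. The fallback blocks the hydroxyl oxygen first; it sets out from 3 and comes back at 5. Silylation (TBSCl, imidazole, CH2Cl2, rt) should give the thermodynamically preferred 4-(tert-butyldimethylsilyloxy)-6-methoxy-3,5-dimethyl-2H-pyran-2-one F5. MeOTf (CH2Cl2, rt) can then methylate only the lactone carbonyl oxygen, giving 4-(tert-butyldimethylsilyloxy)-2,6-dimethoxy-3,5-dimethylpyrylium trifluoromethanesulfonate F6. Aqueous NaHCO3 should cleave the labile Si–O bond, not the O–CH3 bonds, and give 5.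

Further compounds
F1 | step 4 | (11-bromoundecyloxy)(tert-butyl)dimethylsilane | CC(C)(C)[Si](C)(C)OCCCCCCCCCCCBr
F2 | step 4 | [11-(tert-butyldimethylsilyloxy)undecyl]magnesium bromide | CC(C)(C)[Si](C)(C)OCCCCCCCCCCC[Mg]Br
F3 | step 4 | 6-[11-(tert-butyldimethylsilyloxy)undecyl]-2-methoxy-3,5-dimethyl-4H-pyran-4-one | COc1oc(CCCCCCCCCCCO[Si](C)(C)C(C)(C)C)c(C)c(=O)c1C
F4 | step 2 | 5-methoxy-2,4-dimethyl-3,5-dioxopentanoic acid | COC(=O)C(C)C(=O)C(C)C(O)=O
F5 | step 3 | 4-(tert-butyldimethylsilyloxy)-6-methoxy-3,5-dimethyl-2H-pyran-2-one | COC1=C(C)C(O[Si](C)(C)C(C)(C)C)=C(C)C(=O)O1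
F6 | step 3 | 4-(tert-butyldimethylsilyloxy)-2,6-dimethoxy-3,5-dimethylpyrylium trifluoromethanesulfonate | COc1[o+]c(OC)c(C)c(O[Si](C)(C)C(C)(C)C)c1C.[O-]S(=O)(=O)C(F)(F)F
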